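| setting | Friday's | Sunday's | zeta | alpha | epsilon |
|---|---|---|---|---|---|
| substrate | 20 mM | 20 mM | 20 mM | 20 mM | 20 mM |
| catalyst | 3.6 mM | 5.7 mM | 2.6 mM | 2.6 mM | 2.6 mM |
| temperature | −40 °C | −5 °C | −5 °C | −35 °C | 25 °C |
| remark | run made earlier | run made earlier |  |  |  |
| time |  |  | 30 d | 30 d | 30 d |

| run | time / d | target / % | substrate / % |
|---|---|---|---|
| Friday's | 8.00 | 0.3 | 100.2 |
| Friday's | 15.0 | 0.3 | 99.8 |
| Friday's | 30.0 | 0.6 | 98.7 |
| Friday's | 60.0 | 1.1 | 98.9 |
| Friday's | 120 | 2.3 | 96.1 |
| Sunday's | 1.25 | 4.6 | 93.4 |
| Sunday's | 2.50 | 10.6 | 87.1 |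
| Sunday's | 5.00 | 18.2 | 75.0 |
| Sunday's | 10.0 | 32.4 | 56.9 |
| Sunday's | 20.0 | 50.4 | 35.2 |

(standard deviation of a reading: 0.5 percentage points)

* the best flask by amount of target, in percent of the substrate charged; "all alike" if 1.5 percentage points covers them all (zeta / alpha / epsilon / all alike)
* amount of target at the end, in percent of the substrate charged, zeta
* amount of target at the end, in percent of the substrate charged, alpha
* amount of target at the end, in percent of the substrate charged, epsilon

- You cannot tell catalyst from temperature in the two earlier runs, since they changed together; so compare two rates inside one flask, where both settings are shared.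
- Split the substrate lost into two parts: what went to target, and what went by any other route into whatever the readings miss. At 20.0 d in Sunday's run, target holds 50.4% and the missing part is 14 percentage points.
- Call the ratio of these two the split S (a selectivity factor): Sunday's run reads 3.50.
- I assume, untested by any run, that catalyst speeds the target route and leaves the other alone. Then the split per mM of catalyst, σ = S divided by the catalyst charged, reads 0.614 mM⁻¹ on Sunday's run.
- Friday's run, at −40 °C, gives a rougher reading of 0.399 mM⁻¹, its missing part being 1.6 points against a scatter of 0.5 points in each reading.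
- Zeta shares Sunday's temperature, so with 2.6 mM of catalyst I expect S = 1.60. That sends 61.5% of the consumed substrate to target, my figure against the forecast's 77%. No reading shows σ at 25 °C.
- The forecast says epsilon is best, with 39% for zeta, 0.9% for alpha and 74% for epsilon, the last “capped by selectivity at about 75%, an extrapolation with risk”.
- After 30 d the flasks hold 36.8% of target in zeta, 1.01% in alpha and 1.34% in epsilon, so the best is zeta.

    substrate + catalyst ⇌ catalyst + target (K = 1.12, k = 8.23 M⁻¹ h⁻¹, Ea = 72.0 kJ mol⁻¹, ΔH = −49.0 kJ mol⁻¹)
    2 substrate → homo dimer (k = 0.333 M⁻¹ h⁻¹, Ea = 68.0 kJ mol⁻¹)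
    substrate → uncatalysed product (k = 0.0110 h⁻¹, Ea = 107 kJ mol⁻¹)
    (constants at 25 °C)

- Zeta's split comes to 1.57. A second flask, alpha's recipe with 6.5 mM of catalyst, has σ = 0.412 mM⁻¹. Epsilon's split is 0.0137, because target there goes back to substrate: with that way back taken away, epsilon holds 55.3% of target instead of 1.34%.

The runs were computed from invented constants.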